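**Abbreviations and labels.** TBS = tert‑butyldimethylsilyl, TBDPS = tert‑butyldiphenylsilyl, TES = triethylsilyl, Bn = benzyl, Ipc = isopinocampheyl, 9‑BBN = 9‑borabicyclo[3.3.1]nonane, TEMPO = 2,2,6,6‑tetramethylpiperidine N‑oxyl. Core atoms: Ca = C1, Cc = C2, Ch = C3, Cg = C4, Cb = C5, Ce = C7, Cd = C8 of the 6‑oxabicyclo[3.2.1]octane; Cα = the methine of the propanal arm on Cb.

## Analysis of the target

Compound 42 is built on a 6‑oxabicyclo[3.2.1]octane: a cyclohexane (Ca, Cc, Ch, Cg, Cb, Cd) whose Ca and Cb are tied together by a CH2–O bridge (Ce and the ring oxygen), so that a tetrahydrofuran and the carbocycle share Ca, Cd and Cb. Ca is an all‑carbon quaternary centre carrying the dienyl chain, Cb a fully substituted ether carbon carrying the propanal arm, Cc a tertiary carbinol and Cd a CH with the 3‑hydroxypropyl arm. The core has four stereocentres (1S,2S,5R,8S) with Cα (S) beside it: the hydroxypropyl arm on Cd points to the side of the ether bridge, the hydroxyl on Cc is equatorial and cis to Ce with the methyl axial, and the configuration of Cb is tied to that of Ca by the bridge. The chain on Ca is an (E,E)‑diene ending in a cis‑2,5,6,6‑tetramethylcyclohexene (1R,5S) that lies too far from the core to be controlled by it, so it must enter as one enantiomer. Sensitive sites are the α‑methyl‑β‑alkoxy aldehyde (epimerisation at Cα, β‑elimination of the ether oxygen), the doubly allylic ring hydrogen and the diene (acid, oxidants, hydrogenation, radicals), and the tertiary alcohol β to the quaternary Ca. The difficulty is three fully substituted carbons, Ca, Cb and Cc, two of them adjacent and one bearing a stereogenic methine, inside a bridged bicycle. The route rests on Cb: it is α‑oxygenated, fully substituted and separated from Cc by the two methylenes Cg and Ch, so a tertiary α‑oxy radical at Cb and a vinyl ketone on Ca (carbonyl carbon Cc) account for the bond Cb–Cg and for the whole three‑carbon bridge.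

## Retrosynthetic reasoning

**42 back to 39.** The aldehyde and the free primary alcohol are unveiled last. The aldehyde of 41 comes from the primary alcohol of 40, and 40 from the fully silylated 39, in which the oxygen next to Cα carries the most acid‑labile primary silyl group and the propyl arm the most robust one. Cuts of C–O(Si) bonds only are chosen here because the diene excludes oxidative or reductive deprotection, and the order lets one of two primary alcohols be oxidised selectively.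

**39 to 31 and 37.** The chain is cut between its second and third carbon, a C(sp3)–C(sp2) bond. This keeps the diene and the cyclohexene out of the radical step, the hydrogenolysis and the Lewis‑acid steps, makes the route convergent, and fixes the trisubstituted E alkene in the fragment 37. The forward reaction has to join an alkylzinc (38, from iodide 31) to the alkenyl iodide with retention of geometry.

**37 to 32.** The iodo‑diene 37 comes from enyne 35 by syn addition of methyl and metal across the alkyne, which defines the E geometry. Enyne 35 comes from the methyl ketone 33 through enol phosphate 34, and 33 is the (1R,5S)‑cis component of commercial 32. The two ring stereocentres are taken from 32 because nothing in the core could induce them.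

**31 to 25.** Iodide 31 is traced through alcohol 30 to benzyl ether 29. The CH2–O bridge of 29 is the reduced form of the lactone carbonyl of 27 (through lactol 28), so Ce serves as an acyl group that activates Ca for C–C bond formation and is deoxygenated afterwards. The methyl carbinol of 26 and 27 comes from the ketone of 25 by delivery of methyl to the face opposite the lactone bridge.

**25 to 24 (key disconnection).** The bond Cb–Cg is cut. The 2‑oxo group of 25 stands three bonds from Cb, which is the retron of a radical conjugate addition: a radical at Cb and an acryloyl group on Ca. The radical is taken from the carboxylic acid 24 by decarboxylation. One ring and the last core C–C bond are gained, and the configuration of Cb need not be controlled before this step, because the planar radical can only close on the face that carries the acryloyl group.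

**24 to 14, 16 and 21.** The acryloyl group of 24 is the oxidised aldol adduct 23 of acrolein 21 with the enolate of lactone acid 20. The benzyloxyethyl arm of 20 comes from alkylation of lactone 14 with triflate 16, followed by ester hydrolysis (18 to 20). Both bonds are made at Ca next to Cd, and the second electrophile is expected to enter anti to the chain on Cd. Putting the arm in first and the acrolein unit second therefore gives the required configuration at Ca.

**14 to 10.** The lactone carbonyl Ce is the terminal carbon of the vinyl group of 10, brought to the acid level through diol 12 and trapped by the tertiary hydroxyl.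

**10 to 5 and 8.** The bond Cb–Cd is cut. An allylborane (9, from allene 8) adds to the keto group of 5 with allyl transposition. One step forms the bond, the tertiary carbinol and the stereocentre Cd, whose sense is set by the chiral boron substituents and the alkene geometry.

**5 to 1; 8 to 6; 16 to 15.** Keto ester 5 carries Cα from the Roche ester 1 by way of silyl ether 2, Weinreb amide 3 and ethoxy enone 4. Allene 8 comes from pent‑4‑yn‑1‑ol 6 through silyl ether 7 by one‑carbon homologation. Triflate 16 comes from 2‑(benzyloxy)ethanol 15.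

## Alternatives that were turned down

Alternative 1: The bond Cd–Cb is cut instead. A secondary radical at Cd, generated with Bu3SnH from xanthate A1 (either carbinol epimer), would add to the β‑carbon of an exocyclic alkoxyacrylate on an oxepane. This single bond completes the tetrahydrofuran and the carbocycle and gives the bridged ether ester A2.
- For it: radical additions to β‑alkoxyacrylates are a well‑tried way to ether rings; the step is stereoconvergent at the carbinol; it builds two rings with one bond, which is more than the chosen key step does.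
- Against it: A1 is a seven‑membered ether that must already hold the vicinal pair Ca (quaternary) and Cc (tertiary silyloxy carbon). Two stereocentres arise in the key step without a clear controlling element: Cd, as the radical carbon, takes its configuration from the transannular transition state, and Cα is set by hydrogen transfer to an acyclic α‑ester radical beside the new quaternary carbon. The ester on Cα then needs two more redox operations.
- Comparison: the chosen strategy closes only one ring in its key step, but it takes Cα from the chiral pool, fixes Cd beforehand, and leaves only Cb to the cyclisation, where geometry allows a single outcome. Its precursor is assembled on a five‑membered lactone from acyclic pieces, which is shorter than a stereodefined oxepane.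

Alternative 2: The bond Ce–O is cut. The tertiary alcohol at Cb in A3 would be converted into its hypoiodite (PhI(OAc)2, I2, light). The alkoxy radical abstracts hydrogen from the axial methyl on Ca through a six‑membered transition state, and the iodomethyl group is displaced by the oxygen to give the bridged ether A4.
- For it: this remote functionalisation is very dependable on rigid cyclohexanes with a 1,3‑diaxial hydroxyl and methyl, probably more so than a bridging radical closure. It needs no lactone‑to‑ether reduction.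
- Against it: A3 must already contain all four ring stereocentres, including both tertiary oxygen‑bearing carbons and the quaternary Ca, with the Cb hydroxyl and the methyl cis‑diaxial. The alkoxy radical at Cb is flanked by a branched substituent and by ring bonds, so β‑scission (loss of the Cα fragment or ring opening) competes with hydrogen abstraction.
- Comparison: the alternative is stronger in the precedent for its key reaction. The chosen strategy offers instead a precursor whose Cb configuration is irrelevant and whose other centres come from 1,2‑induction on a lactone, so the stereochemical load before the key step is much smaller.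

Alternative 3: Both tertiary C–O bonds (Cb–O and Cc–O) are cut. Photosensitised singlet oxygen would add (4+2) to the 1,4‑disubstituted cyclohexa‑1,3‑diene A5 to give endoperoxide A6. Reduction of the O–O bond and the alkene and closure of the Cb oxygen onto the activated hydroxymethyl group would follow.
- For it: two C–O bonds form in one step, and their cis relation, which the target needs, is guaranteed by the mechanism. No reagent‑based oxygenation of hindered carbons is required. On this point it is more economical than the chosen route, which needs a methyl addition and a two‑stage lactone reduction.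
- Against it: the oxygen must add to the diene face that carries the hydroxymethyl group on Ca and the silyloxypropyl chain on Cd. That is the face shielded by the chain on the allylic Cd, and at Ca the two faces differ only by CH2OH against a protected hydroxyethyl group, so face selection rests on weak and opposed effects. Ene reactions at the methyl group and at Cα–H compete, and a quaternary cyclohexadiene is not a short starting point.
- Comparison: the chosen strategy sets every centre through a neighbour relation (anti alkylation next to Cd, bridging at Cb, axial attack at Cc) and not through face discrimination by remote groups.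

Key step: step 15

## Route

Assumption: commercial α‑irone 32 is taken to be the racemic mixture of cis‑ and trans‑α‑irone with some β‑irone; and in step 7 the ester group of 5 is taken to occupy the axial site of the chair, which gives 10 as the 2S epimer (the 2R epimer would carry the same Cd centre and converge in step 15).

Step 1
Reactants: 1 methyl (R)‑3‑hydroxy‑2‑methylpropanoate
Product: 2 methyl (R)‑3‑(TBS‑oxy)‑2‑methylpropanoate
Conditions: TBSCl, imidazole, DMF, 0 °C → rt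
Reagents that add atoms: tert‑butyldimethylsilyl chloride, CC(C)(C)[Si](C)(C)Cl
Why: Imidazole‑promoted silylation of the primary alcohol; the stereocentre (the later Cα) is untouched, and a silyl ether can be removed at the end without oxidants in the presence of the diene.

Step 2
Reactants: 2 methyl (R)‑3‑(TBS‑oxy)‑2‑methylpropanoate
Product: 3 (R)‑3‑(TBS‑oxy)‑N‑methoxy‑N,2‑dimethylpropanamide
Conditions: MeNH(OMe)·HCl, i‑PrMgCl, THF, −20 → 0 °C
Reagents that add atoms: N,O‑dimethylhydroxylamine hydrochloride, CNOC.Cl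
Why: Weinreb amide formation from the ester with the magnesium amide; the conditions are cold and non‑enolising, so the α‑stereocentre is kept.

Step 3
Reactants: 3 (R)‑3‑(TBS‑oxy)‑N‑methoxy‑N,2‑dimethylpropanamide
Product: 4 (R)‑5‑(TBS‑oxy)‑2‑ethoxy‑4‑methylpent‑1‑en‑3‑one
Conditions: CH2=CHOEt, t‑BuLi, THF, −78 → 0 °C; then 3, −78 °C; aq NH4Cl
Reagents that add atoms: ethyl vinyl ether, C=COCC
Why: Ketone synthesis from a Weinreb amide: 1‑ethoxyvinyllithium adds once because the chelated tetrahedral adduct survives until work‑up, so the α‑centre is not exposed to base as a ketone.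

Step 4
Reactants: 4 (R)‑5‑(TBS‑oxy)‑2‑ethoxy‑4‑methylpent‑1‑en‑3‑one
Product: 5 ethyl (R)‑4‑(TBS‑oxy)‑3‑methyl‑2‑oxobutanoate
Conditions: O3, CH2Cl2, −78 °C; Me2S, −78 °C → rt
Reagents that add atoms: ozone, [O-][O+]=O
Why: Ozonolysis of the electron‑rich enol ether turns the ethoxyvinyl group into the ethyl ester carbonyl under neutral conditions; 5 is enolisable at Cα and should be used at once without chromatography.

Step 5
Reactants: 6 pent‑4‑yn‑1‑ol
Product: 7 tert‑butyl(pent‑4‑yn‑1‑yloxy)diphenylsilane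
Conditions: TBDPSCl, imidazole, CH2Cl2, rt
Reagents that add atoms: tert‑butyl(chloro)diphenylsilane, CC(C)(C)[Si](Cl)(c1ccccc1)c1ccccc1
Why: Silylation of the primary alcohol; the TBDPS ether is the most acid‑stable silyl group of the route and is meant to fall last.

Step 6
Reactants: 7 tert‑butyl(pent‑4‑yn‑1‑yloxy)diphenylsilane
Product: 8 tert‑butyl(hexa‑4,5‑dien‑1‑yloxy)diphenylsilane
Conditions: (CH2O)n, CuBr, i‑Pr2NH, 1,4‑dioxane, reflux
Reagents that add atoms: paraformaldehyde (as formaldehyde), C=O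
Why: Crabbé homologation: the copper acetylide gives the propargylic amine with formaldehyde and the amine, and a 1,5‑hydride shift releases the terminal allene and the imine.

Step 7
Reactants: 8 tert‑butyl(hexa‑4,5‑dien‑1‑yloxy)diphenylsilane; 5 ethyl (R)‑4‑(TBS‑oxy)‑3‑methyl‑2‑oxobutanoate
Product: 10 ethyl (2S,3S)‑2‑[(2R)‑1‑(TBS‑oxy)propan‑2‑yl]‑6‑(TBDPS‑oxy)‑3‑ethenyl‑2‑hydroxyhexanoate, via (E)‑allylbis(isopinocampheyl)borane 9 (not isolated)
Conditions: (+)‑α‑pinene, BH3·SMe2, THF, 0 °C; 8, 0 °C → rt; 5, −78 °C; NaBO3·4H2O, THF/H2O, rt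
Reagents that add atoms: none
Why: Allene hydroboration followed by allylboration: the dialkylborane adds to the terminal double bond of 8, and the allylborane settles as the E isomer by 1,3‑boratropic shift before it meets the ketone of 5 in a chair transition state (branched alkyl group equatorial, ester axial). The isopinocampheyl groups from (+)‑α‑pinene favour the chair that bonds the Si face of aldehydes; with the E geometry this gives 3S at Cd, and since the Felkin preference of the α‑stereocentre towards an E reagent is weak, the reagent should decide. C2 (Cb) is expected as 2S but is erased in step 15, so only the face of the allyl unit has to be controlled.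

Step 8
Reactants: 10 ethyl (2S,3S)‑2‑[(2R)‑1‑(TBS‑oxy)propan‑2‑yl]‑6‑(TBDPS‑oxy)‑3‑ethenyl‑2‑hydroxyhexanoate
Product: 12 ethyl (2S,3S)‑2‑[(2R)‑1‑(TBS‑oxy)propan‑2‑yl]‑6‑(TBDPS‑oxy)‑2‑hydroxy‑3‑(2‑hydroxyethyl)hexanoate, via B‑alkyl‑9‑BBN adduct 11 (not isolated)
Conditions: 9‑BBN, THF, 0 °C → rt; NaBO3·4H2O, H2O, rt
Reagents that add atoms: sodium perborate tetrahydrate (written as the anhydrous monomer), [Na+].[O-]OB=O
Why: Anti‑Markovnikov hydroboration of the monosubstituted alkene and oxidation with retention; the mild perborate work‑up is chosen so that the ester is neither hydrolysed nor closed to the six‑membered lactone by the new primary alcohol.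

Step 9
Reactants: 12 ethyl (2S,3S)‑2‑[(2R)‑1‑(TBS‑oxy)propan‑2‑yl]‑6‑(TBDPS‑oxy)‑2‑hydroxy‑3‑(2‑hydroxyethyl)hexanoate
Product: 14 ethyl (2S,3S)‑2‑[(2R)‑1‑(TBS‑oxy)propan‑2‑yl]‑3‑[3‑(TBDPS‑oxy)propyl]‑5‑oxooxolane‑2‑carboxylate, via 5‑hydroxyoxolane lactol 13 (not isolated)
Conditions: TEMPO (cat.), PhI(OAc)2, CH2Cl2, rt
Reagents that add atoms: none
Why: Oxidative lactonisation of a 1,4‑diol: the oxoammonium salt oxidises the primary alcohol, the aldehyde is trapped by the tertiary hydroxyl as the five‑membered lactol, and this is oxidised again to the γ‑lactone.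

Step 10
Reactants: 15 2‑(benzyloxy)ethanol
Product: 16 2‑(benzyloxy)ethyl trifluoromethanesulfonate
Conditions: Tf2O, 2,6‑lutidine, CH2Cl2, −78 °C
Reagents that add atoms: trifluoromethanesulfonic anhydride, O=S(=O)(OS(=O)(=O)C(F)(F)F)C(F)(F)F
Why: Sulfonylation of the primary alcohol; the triflate is used cold and crude, because β‑alkoxyethyl halides are too sluggish for a clean enolate alkylation.

Step 11
Reactants: 14 ethyl (2S,3S)‑2‑[(2R)‑1‑(TBS‑oxy)propan‑2‑yl]‑3‑[3‑(TBDPS‑oxy)propyl]‑5‑oxooxolane‑2‑carboxylate; 16 2‑(benzyloxy)ethyl trifluoromethanesulfonate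
Product: 18 ethyl (2S,3S,4S)‑4‑[2‑(benzyloxy)ethyl]‑2‑[(2R)‑1‑(TBS‑oxy)propan‑2‑yl]‑3‑[3‑(TBDPS‑oxy)propyl]‑5‑oxooxolane‑2‑carboxylate, via lithium enolate 17 (not isolated)
Conditions: LiN(i‑Pr)2, THF, −78 °C; 16, −78 → −40 °C
Reagents that add atoms: none
Why: Alkylation of the lactone enolate (the only enolisable position) with a primary triflate; the electrophile should enter anti to the chain on the adjacent Cd, but this centre is planarised again in step 13, so its configuration does not matter.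

Step 12
Reactants: 18 ethyl (2S,3S,4S)‑4‑[2‑(benzyloxy)ethyl]‑2‑[(2R)‑1‑(TBS‑oxy)propan‑2‑yl]‑3‑[3‑(TBDPS‑oxy)propyl]‑5‑oxooxolane‑2‑carboxylate
Product: 20 (2S,3S,4S)‑4‑[2‑(benzyloxy)ethyl]‑2‑[(2R)‑1‑(TBS‑oxy)propan‑2‑yl]‑3‑[3‑(TBDPS‑oxy)propyl]‑5‑oxooxolane‑2‑carboxylic acid, via ring‑opened hydroxy diacid lithium salt 19 (not isolated)
Conditions: LiOH, THF/H2O, rt → 40 °C; 1 M HCl to pH 3; CH2Cl2, rt
Reagents that add atoms: lithium hydroxide, [Li+].[OH-]
Why: Saponification of the α‑alkoxy ester (the lactone opens as well) and acid‑induced reclosure of the γ‑lactone onto the tertiary hydroxyl. The ester is cleaved here because no ester can be cleaved safely once the vinyl ketone is in place; epimerisation at C4 is of no consequence.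

Step 13
Reactants: 20 (2S,3S,4S)‑4‑[2‑(benzyloxy)ethyl]‑2‑[(2R)‑1‑(TBS‑oxy)propan‑2‑yl]‑3‑[3‑(TBDPS‑oxy)propyl]‑5‑oxooxolane‑2‑carboxylic acid; 21 acrolein
Product: 23 (2S,3S,4R)‑4‑[2‑(benzyloxy)ethyl]‑2‑[(2R)‑1‑(TBS‑oxy)propan‑2‑yl]‑3‑[3‑(TBDPS‑oxy)propyl]‑4‑(1‑hydroxyprop‑2‑en‑1‑yl)‑5‑oxooxolane‑2‑carboxylic acid (both carbinol epimers), via dilithium carboxylate enolate 22 (not isolated)
Conditions: LiN(i‑Pr)2 (2.3 equiv), THF, −78 → −40 °C; 21, −78 °C; AcOH, −78 °C
Reagents that add atoms: none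
Why: Aldol addition of the lithium enolate (as the carboxylate–enolate dianion) to the carbonyl group of acrolein, the normal 1,2‑course for lithium enolates at −78 °C. The aldehyde approaches the planar enolate anti to the silyloxypropyl chain on the adjacent Cd, so the new bond stands trans to that chain and the benzyloxyethyl arm cis to it, which sets Ca (4R); the cold acidic quench prevents retro‑aldol.

Step 14
Reactants: 23 (2S,3S,4R)‑4‑[2‑(benzyloxy)ethyl]‑2‑[(2R)‑1‑(TBS‑oxy)propan‑2‑yl]‑3‑[3‑(TBDPS‑oxy)propyl]‑4‑(1‑hydroxyprop‑2‑en‑1‑yl)‑5‑oxooxolane‑2‑carboxylic acid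
Product: 24 (2S,3S,4R)‑4‑[2‑(benzyloxy)ethyl]‑2‑[(2R)‑1‑(TBS‑oxy)propan‑2‑yl]‑3‑[3‑(TBDPS‑oxy)propyl]‑5‑oxo‑4‑(prop‑2‑enoyl)oxolane‑2‑carboxylic acid
Conditions: Dess–Martin periodinane, CH2Cl2, 0 °C → rt
Reagents that add atoms: none
Why: Oxidation of the allylic alcohol to the vinyl ketone under non‑basic conditions that tolerate the free acid; both carbinol epimers converge, the quaternary α‑carbon excludes enolisation, and 24 is used directly.

Step 15
Reactants: 24 (2S,3S,4R)‑4‑[2‑(benzyloxy)ethyl]‑2‑[(2R)‑1‑(TBS‑oxy)propan‑2‑yl]‑3‑[3‑(TBDPS‑oxy)propyl]‑5‑oxo‑4‑(prop‑2‑enoyl)oxolane‑2‑carboxylic acid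
Product: 25 (1R,5R,8S)‑1‑[2‑(benzyloxy)ethyl]‑5‑[(2R)‑1‑(TBS‑oxy)propan‑2‑yl]‑8‑[3‑(TBDPS‑oxy)propyl]‑6‑oxabicyclo[3.2.1]octane‑2,7‑dione
Conditions: Ir[dF(CF3)ppy]2(dtbbpy)PF6 (2 mol %), K2HPO4, DMF (0.01 M), blue LEDs (450 nm), rt, degassed
Reagents that add atoms: none
Why: The carboxylate of 24 is oxidised by the photoexcited iridium catalyst (trivalent iridium in its excited state); the carboxyl radical loses CO2 and leaves a tertiary radical at Cb that is stabilised by the ring oxygen and is planar, so the C2 configuration of 24 plays no part. This nucleophilic radical adds to the unsubstituted terminus of the vinyl ketone, and the α‑keto radical formed is reduced by the divalent iridium complex to the enolate and protonated, which closes the catalytic cycle. The closest known reaction type is the photoredox decarboxylative Giese addition of α‑oxygenated carboxylic acids to enones, which is also known in intramolecular form. The ring closed is the cyclohexanone (Cb, Cg, Ch, Cc, Ca, Cd), in the 6‑endo‑trig mode of a 4‑oxohex‑5‑enyl radical; 5‑exo closure would mean attack at the α‑carbon of the enone and a primary radical, so polarity and radical stability both favour 6‑endo. The new stereocentre is Cb: the radical centre and the acryloyl group on Ca are 1,3 on the five‑membered lactone, and the three‑atom chain can reach Cb only on the face of the lactone on which it stands, so Cb is fixed by Ca (set in step 13) and the cis‑bridged bicycle results. The step needs the intramolecular addition to outrun reduction of the radical, intermolecular addition and polymerisation of the vinyl ketone; high dilution and the weak base serve this, and the silyl and benzyl ethers lie outside the oxidising reach of the catalyst.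

Step 16
Reactants: 25 (1R,5R,8S)‑1‑[2‑(benzyloxy)ethyl]‑5‑[(2R)‑1‑(TBS‑oxy)propan‑2‑yl]‑8‑[3‑(TBDPS‑oxy)propyl]‑6‑oxabicyclo[3.2.1]octane‑2,7‑dione
Product: 26 (1R,2S,5R,8S)‑1‑[2‑(benzyloxy)ethyl]‑5‑[(2R)‑1‑(TBS‑oxy)propan‑2‑yl]‑8‑[3‑(TBDPS‑oxy)propyl]‑2‑hydroxy‑2‑methyl‑6‑oxabicyclo[3.2.1]octan‑7‑one
Conditions: CeCl3, MeLi, THF, −78 °C; aq NH4Cl, −78 °C
Reagents that add atoms: methyllithium, [Li]C
Why: 1,2‑Addition of the weakly basic methylcerium reagent to the hindered ketone, without enolisation and without attack on the bridged lactone. The axial lactone bridge on Ca blocks the equatorial trajectory, so methyl enters axially, anti to the bridge, past only the axial hydrogens on Cg and Cd; this gives the axial methyl and the equatorial hydroxyl cis to Ce (2S). The cold quench avoids retro‑aldol of the β‑alkoxide.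

Step 17
Reactants: 26 (1R,2S,5R,8S)‑1‑[2‑(benzyloxy)ethyl]‑5‑[(2R)‑1‑(TBS‑oxy)propan‑2‑yl]‑8‑[3‑(TBDPS‑oxy)propyl]‑2‑hydroxy‑2‑methyl‑6‑oxabicyclo[3.2.1]octan‑7‑one
Product: 27 (1R,2S,5R,8S)‑1‑[2‑(benzyloxy)ethyl]‑5‑[(2R)‑1‑(TBS‑oxy)propan‑2‑yl]‑8‑[3‑(TBDPS‑oxy)propyl]‑2‑methyl‑2‑(TES‑oxy)‑6‑oxabicyclo[3.2.1]octan‑7‑one
Conditions: Et3SiOTf, 2,6‑lutidine, CH2Cl2, −78 → 0 °C
Reagents that add atoms: triethylsilyl trifluoromethanesulfonate, CC[Si](CC)(CC)OS(=O)(=O)C(F)(F)F
Why: Silylation of the hindered tertiary alcohol with the silyl triflate; it shields the alcohol from the Lewis acid of step 19 and keeps an acidic proton away from the organozinc of step 25.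

Step 18
Reactants: 27 (1R,2S,5R,8S)‑1‑[2‑(benzyloxy)ethyl]‑5‑[(2R)‑1‑(TBS‑oxy)propan‑2‑yl]‑8‑[3‑(TBDPS‑oxy)propyl]‑2‑methyl‑2‑(TES‑oxy)‑6‑oxabicyclo[3.2.1]octan‑7‑one
Product: 28 (1R,2S,5R,8S)‑1‑[2‑(benzyloxy)ethyl]‑5‑[(2R)‑1‑(TBS‑oxy)propan‑2‑yl]‑8‑[3‑(TBDPS‑oxy)propyl]‑2‑methyl‑2‑(TES‑oxy)‑6‑oxabicyclo[3.2.1]octan‑7‑ol (anomers)
Conditions: i‑Bu2AlH, CH2Cl2, −78 °C; aq potassium sodium tartrate
Reagents that add atoms: none
Why: Partial reduction of the lactone: the tetrahedral aluminate is stable at −78 °C, and the bridged lactol it releases has little tendency to open to the hydroxy aldehyde.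

Step 19
Reactants: 28 (1R,2S,5R,8S)‑1‑[2‑(benzyloxy)ethyl]‑5‑[(2R)‑1‑(TBS‑oxy)propan‑2‑yl]‑8‑[3‑(TBDPS‑oxy)propyl]‑2‑methyl‑2‑(TES‑oxy)‑6‑oxabicyclo[3.2.1]octan‑7‑ol
Product: 29 (1S,2S,5R,8S)‑1‑[2‑(benzyloxy)ethyl]‑5‑[(2R)‑1‑(TBS‑oxy)propan‑2‑yl]‑8‑[3‑(TBDPS‑oxy)propyl]‑2‑methyl‑2‑(TES‑oxy)‑6‑oxabicyclo[3.2.1]octane
Conditions: Et3SiH, BF3·OEt2, CH2Cl2, −78 → −40 °C
Reagents that add atoms: none
Why: Reductive deoxygenation of the lactol: the Lewis acid ionises it to the oxocarbenium ion, whose C=O+ lies in the two‑atom bridge and not at a bridgehead, and the silane delivers hydride. Ce becomes a methylene, so no stereocentre is involved; the descriptor of C1 changes by priority only.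

Step 20
Reactants: 29 (1S,2S,5R,8S)‑1‑[2‑(benzyloxy)ethyl]‑5‑[(2R)‑1‑(TBS‑oxy)propan‑2‑yl]‑8‑[3‑(TBDPS‑oxy)propyl]‑2‑methyl‑2‑(TES‑oxy)‑6‑oxabicyclo[3.2.1]octane
Product: 30 2‑[(1S,2S,5R,8S)‑5‑[(2R)‑1‑(TBS‑oxy)propan‑2‑yl]‑8‑[3‑(TBDPS‑oxy)propyl]‑2‑methyl‑2‑(TES‑oxy)‑6‑oxabicyclo[3.2.1]octan‑1‑yl]ethanol
Conditions: H2 (1 atm), Pd/C, EtOAc, rt
Reagents that add atoms: none
Why: Hydrogenolysis of the benzyl ether at a stage without any alkene; silyl ethers are stable in the aprotic solvent.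

Step 21
Reactants: 30 2‑[(1S,2S,5R,8S)‑5‑[(2R)‑1‑(TBS‑oxy)propan‑2‑yl]‑8‑[3‑(TBDPS‑oxy)propyl]‑2‑methyl‑2‑(TES‑oxy)‑6‑oxabicyclo[3.2.1]octan‑1‑yl]ethanol
Product: 31 (1S,2S,5R,8S)‑1‑(2‑iodoethyl)‑5‑[(2R)‑1‑(TBS‑oxy)propan‑2‑yl]‑8‑[3‑(TBDPS‑oxy)propyl]‑2‑methyl‑2‑(TES‑oxy)‑6‑oxabicyclo[3.2.1]octane
Conditions: I2, PPh3, imidazole, CH2Cl2, 0 °C → rt
Reagents that add atoms: iodine, II
Why: Appel‑type iodination of the primary alcohol through the alkoxyphosphonium salt; SN2 at an unhindered CH2 two bonds from the quaternary carbon.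

Step 22
Reactants: 32 α‑irone (commercial racemic mixture of cis‑ and trans‑α‑irone with some β‑irone)
Product: 33 (3E)‑4‑[(1R,5S)‑2,5,6,6‑tetramethylcyclohex‑2‑en‑1‑yl]but‑3‑en‑2‑one ((1R,5S)‑cis‑α‑irone)
Conditions: preparative HPLC on silica (hexane/EtOAc) for the cis‑α isomer; then preparative HPLC on cellulose tris(3,5‑dimethylphenylcarbamate), hexane/i‑PrOH
Reagents that add atoms: none
Why: A separation, no bond is made: cis‑α‑irone is a diastereomer of trans‑α‑irone and a double‑bond isomer of β‑irone and can be taken out on silica, and its enantiomers should be separable on a polysaccharide phase. The ring centres cannot be induced later, so the enantiomer is fixed here.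

Step 23
Reactants: 33 (3E)‑4‑[(1R,5S)‑2,5,6,6‑tetramethylcyclohex‑2‑en‑1‑yl]but‑3‑en‑2‑one
Product: 35 (3E)‑4‑[(1R,5S)‑2,5,6,6‑tetramethylcyclohex‑2‑en‑1‑yl]but‑3‑en‑1‑yne, via dienyl diethyl phosphate 34 (not isolated)
Conditions: LiN(i‑Pr)2, THF, −78 °C; ClP(O)(OEt)2, −78 °C → rt; LiN(i‑Pr)2 (2.3 equiv), −78 °C → rt; H2O
Reagents that add atoms: none
Why: Methyl ketone to terminal alkyne: kinetic deprotonation at the methyl group, O‑phosphorylation, and amide‑induced elimination of diethyl phosphate from the enol phosphate. The hindered, doubly allylic ring hydrogen should not be removed at low temperature, and the second equivalent of base is used up as the acetylide.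

Step 24
Reactants: 35 (3E)‑4‑[(1R,5S)‑2,5,6,6‑tetramethylcyclohex‑2‑en‑1‑yl]but‑3‑en‑1‑yne
Product: 37 (1E,3E)‑1‑iodo‑2‑methyl‑4‑[(1R,5S)‑2,5,6,6‑tetramethylcyclohex‑2‑en‑1‑yl]buta‑1,3‑diene, via (E)‑dienyldimethylalane 36 (not isolated)
Conditions: Me3Al, Cp2ZrCl2, CH2Cl2, 0 °C → rt; I2, THF, −30 → 0 °C
Reagents that add atoms: trimethylaluminium, C[Al](C)C; iodine, II
Why: Zirconium‑catalysed syn methylalumination of the terminal alkyne (Negishi carboalumination) puts methyl on the inner and aluminium on the terminal carbon; iodinolysis with retention gives the E iodide.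

Step 25
Reactants: 31 (1S,2S,5R,8S)‑1‑(2‑iodoethyl)‑5‑[(2R)‑1‑(TBS‑oxy)propan‑2‑yl]‑8‑[3‑(TBDPS‑oxy)propyl]‑2‑methyl‑2‑(TES‑oxy)‑6‑oxabicyclo[3.2.1]octane; 37 (1E,3E)‑1‑iodo‑2‑methyl‑4‑[(1R,5S)‑2,5,6,6‑tetramethylcyclohex‑2‑en‑1‑yl]buta‑1,3‑diene
Product: 39 (1S,2S,5R,8S)‑5‑[(2R)‑1‑(TBS‑oxy)propan‑2‑yl]‑8‑[3‑(TBDPS‑oxy)propyl]‑2‑methyl‑1‑[(3E,5E)‑4‑methyl‑6‑[(1R,5S)‑2,5,6,6‑tetramethylcyclohex‑2‑en‑1‑yl]hexa‑3,5‑dien‑1‑yl]‑2‑(TES‑oxy)‑6‑oxabicyclo[3.2.1]octane, via alkylzinc iodide 38 (not isolated)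
Conditions: Zn (activated with BrCH2CH2Br and Me3SiCl), LiCl, THF, 40 °C; 37, PdCl2(dppf) (5 mol %), THF, rt
Reagents that add atoms: none
Why: Zinc insertion into the primary C–I bond and Negishi C(sp3)–C(sp2) cross‑coupling with the alkenyl iodide at zerovalent palladium formed from the precatalyst; oxidative addition and reductive elimination keep the E geometry, and all hydroxyl groups are silylated.

Step 26
Reactants: 39 (1S,2S,5R,8S)‑5‑[(2R)‑1‑(TBS‑oxy)propan‑2‑yl]‑8‑[3‑(TBDPS‑oxy)propyl]‑2‑methyl‑1‑[(3E,5E)‑4‑methyl‑6‑[(1R,5S)‑2,5,6,6‑tetramethylcyclohex‑2‑en‑1‑yl]hexa‑3,5‑dien‑1‑yl]‑2‑(TES‑oxy)‑6‑oxabicyclo[3.2.1]octane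
Product: 40 (2R)‑2‑[(1S,2S,5R,8S)‑8‑[3‑(TBDPS‑oxy)propyl]‑2‑hydroxy‑2‑methyl‑1‑[(3E,5E)‑4‑methyl‑6‑[(1R,5S)‑2,5,6,6‑tetramethylcyclohex‑2‑en‑1‑yl]hexa‑3,5‑dien‑1‑yl]‑6‑oxabicyclo[3.2.1]octan‑5‑yl]propan‑1‑ol
Conditions: camphorsulfonic acid (cat.), MeOH/CH2Cl2, 0 °C → rt
Reagents that add atoms: none
Why: Acid‑catalysed methanolysis of silyl ethers removes the primary TBS and the tertiary TES group, while the primary TBDPS ether solvolyses far more slowly under acid; the mild acid leaves the diene and the doubly allylic position alone.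

Step 27
Reactants: 40 (2R)‑2‑[(1S,2S,5R,8S)‑8‑[3‑(TBDPS‑oxy)propyl]‑2‑hydroxy‑2‑methyl‑1‑[(3E,5E)‑4‑methyl‑6‑[(1R,5S)‑2,5,6,6‑tetramethylcyclohex‑2‑en‑1‑yl]hexa‑3,5‑dien‑1‑yl]‑6‑oxabicyclo[3.2.1]octan‑5‑yl]propan‑1‑ol
Product: 41 (2S)‑2‑[(1S,2S,5R,8S)‑8‑[3‑(TBDPS‑oxy)propyl]‑2‑hydroxy‑2‑methyl‑1‑[(3E,5E)‑4‑methyl‑6‑[(1R,5S)‑2,5,6,6‑tetramethylcyclohex‑2‑en‑1‑yl]hexa‑3,5‑dien‑1‑yl]‑6‑oxabicyclo[3.2.1]octan‑5‑yl]propanal
Conditions: Dess–Martin periodinane, pyridine, CH2Cl2, 0 °C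
Reagents that add atoms: none
Why: Oxidation of the only primary alcohol; the tertiary alcohol cannot be oxidised and the diene is inert to the periodinane. The buffer keeps Cα from epimerising; its descriptor changes from R to S by priority only.

Step 28
Reactants: 41 (2S)‑2‑[(1S,2S,5R,8S)‑8‑[3‑(TBDPS‑oxy)propyl]‑2‑hydroxy‑2‑methyl‑1‑[(3E,5E)‑4‑methyl‑6‑[(1R,5S)‑2,5,6,6‑tetramethylcyclohex‑2‑en‑1‑yl]hexa‑3,5‑dien‑1‑yl]‑6‑oxabicyclo[3.2.1]octan‑5‑yl]propanal
Product: 42 (2S)‑2‑[(1S,2S,5R,8S)‑2‑hydroxy‑8‑(3‑hydroxypropyl)‑2‑methyl‑1‑[(3E,5E)‑4‑methyl‑6‑[(1R,5S)‑2,5,6,6‑tetramethylcyclohex‑2‑en‑1‑yl]hexa‑3,5‑dien‑1‑yl]‑6‑oxabicyclo[3.2.1]octan‑5‑yl]propanal (CNP0419303.1)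
Conditions: HF·pyridine, pyridine, THF, 0 °C → rt
Reagents that add atoms: none
Why: Fluoride‑induced cleavage of the last silyl ether under buffered, non‑basic conditions, so the α‑methyl‑β‑alkoxy aldehyde should neither epimerise nor lose the ether oxygen by elimination.

## Compound list

1 | methyl (R)‑3‑hydroxy‑2‑methylpropanoate (Roche ester) | COC(=O)[C@H](C)CO | starting material
2 | methyl (R)‑3‑(TBS‑oxy)‑2‑methylpropanoate | COC(=O)[C@H](C)CO[Si](C)(C)C(C)(C)C | intermediate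
3 | (R)‑3‑(TBS‑oxy)‑N‑methoxy‑N,2‑dimethylpropanamide | CON(C)C(=O)[C@H](C)CO[Si](C)(C)C(C)(C)C | intermediate
4 | (R)‑5‑(TBS‑oxy)‑2‑ethoxy‑4‑methylpent‑1‑en‑3‑one | CCOC(=C)C(=O)[C@H](C)CO[Si](C)(C)C(C)(C)C | intermediate
5 | ethyl (R)‑4‑(TBS‑oxy)‑3‑methyl‑2‑oxobutanoate | CCOC(=O)C(=O)[C@H](C)CO[Si](C)(C)C(C)(C)C | intermediate
6 | pent‑4‑yn‑1‑ol | C#CCCCO | starting material
7 | tert‑butyl(pent‑4‑yn‑1‑yloxy)diphenylsilane | C#CCCCO[Si](c1ccccc1)(c1ccccc1)C(C)(C)C | intermediate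
8 | tert‑butyl(hexa‑4,5‑dien‑1‑yloxy)diphenylsilane | C=C=CCCCO[Si](c1ccccc1)(c1ccccc1)C(C)(C)C | intermediate
9 | [(2E)‑6‑(TBDPS‑oxy)hex‑2‑en‑1‑yl]bis[(1R,2S,3R,5R)‑2,6,6‑trimethylbicyclo[3.1.1]heptan‑3‑yl]borane (not isolated) | CC(C)(C)[Si](OCCC/C=C/CB([C@@H]1C[C@@H]2C[C@H]([C@H]1C)C2(C)C)[C@@H]1C[C@@H]2C[C@H]([C@H]1C)C2(C)C)(c1ccccc1)c1ccccc1 | intermediate
10 | ethyl (2S,3S)‑2‑[(2R)‑1‑(TBS‑oxy)propan‑2‑yl]‑6‑(TBDPS‑oxy)‑3‑ethenyl‑2‑hydroxyhexanoate | CCOC(=O)[C@@](O)([C@H](C)CO[Si](C)(C)C(C)(C)C)[C@H](C=C)CCCO[Si](c1ccccc1)(c1ccccc1)C(C)(C)C | intermediate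
11 | B‑alkyl‑9‑BBN adduct of 10, boron on the terminal carbon of the former vinyl group (not isolated) | CCOC(=O)[C@@](O)([C@H](C)CO[Si](C)(C)C(C)(C)C)[C@H](CCB1C2CCCC1CCC2)CCCO[Si](c1ccccc1)(c1ccccc1)C(C)(C)C | intermediate
12 | ethyl (2S,3S)‑2‑[(2R)‑1‑(TBS‑oxy)propan‑2‑yl]‑6‑(TBDPS‑oxy)‑2‑hydroxy‑3‑(2‑hydroxyethyl)hexanoate | CCOC(=O)[C@@](O)([C@H](C)CO[Si](C)(C)C(C)(C)C)[C@H](CCO)CCCO[Si](c1ccccc1)(c1ccccc1)C(C)(C)C | intermediate
13 | ethyl (2S,3S)‑2‑[(2R)‑1‑(TBS‑oxy)propan‑2‑yl]‑3‑[3‑(TBDPS‑oxy)propyl]‑5‑hydroxyoxolane‑2‑carboxylate, anomers (not isolated) | CCOC(=O)[C@]1([C@H](C)CO[Si](C)(C)C(C)(C)C)OC(O)C[C@@H]1CCCO[Si](c2ccccc2)(c2ccccc2)C(C)(C)C | intermediate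
14 | ethyl (2S,3S)‑2‑[(2R)‑1‑(TBS‑oxy)propan‑2‑yl]‑3‑[3‑(TBDPS‑oxy)propyl]‑5‑oxooxolane‑2‑carboxylate | CCOC(=O)[C@]1([C@H](C)CO[Si](C)(C)C(C)(C)C)OC(=O)C[C@@H]1CCCO[Si](c2ccccc2)(c2ccccc2)C(C)(C)C | intermediate
15 | 2‑(benzyloxy)ethanol | OCCOCc1ccccc1 | starting material
16 | 2‑(benzyloxy)ethyl trifluoromethanesulfonate | O=S(=O)(OCCOCc1ccccc1)C(F)(F)F | intermediate
17 | lithium enolate of 14 (not isolated) | CCOC(=O)[C@]1([C@H](C)CO[Si](C)(C)C(C)(C)C)OC(O[Li])=C[C@@H]1CCCO[Si](c2ccccc2)(c2ccccc2)C(C)(C)C | intermediate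
18 | ethyl (2S,3S,4S)‑4‑[2‑(benzyloxy)ethyl]‑2‑[(2R)‑1‑(TBS‑oxy)propan‑2‑yl]‑3‑[3‑(TBDPS‑oxy)propyl]‑5‑oxooxolane‑2‑carboxylate | CCOC(=O)[C@]1([C@H](C)CO[Si](C)(C)C(C)(C)C)OC(=O)[C@@H](CCOCc2ccccc2)[C@@H]1CCCO[Si](c3ccccc3)(c3ccccc3)C(C)(C)C | intermediate
19 | ring‑opened hydroxy diacid of 18, formed as its lithium salt (not isolated) | OC(=O)[C@@](O)([C@H](C)CO[Si](C)(C)C(C)(C)C)[C@@H](CCCO[Si](c1ccccc1)(c1ccccc1)C(C)(C)C)[C@H](CCOCc1ccccc1)C(=O)O | intermediate
20 | (2S,3S,4S)‑4‑[2‑(benzyloxy)ethyl]‑2‑[(2R)‑1‑(TBS‑oxy)propan‑2‑yl]‑3‑[3‑(TBDPS‑oxy)propyl]‑5‑oxooxolane‑2‑carboxylic acid | OC(=O)[C@]1([C@H](C)CO[Si](C)(C)C(C)(C)C)OC(=O)[C@@H](CCOCc2ccccc2)[C@@H]1CCCO[Si](c3ccccc3)(c3ccccc3)C(C)(C)C | intermediate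
21 | acrolein | C=CC=O | starting material
22 | dilithium carboxylate enolate of 20 (not isolated) | [Li]OC(=O)[C@]1([C@H](C)CO[Si](C)(C)C(C)(C)C)OC(O[Li])=C(CCOCc2ccccc2)[C@@H]1CCCO[Si](c3ccccc3)(c3ccccc3)C(C)(C)C | intermediate
23 | (2S,3S,4R)‑4‑[2‑(benzyloxy)ethyl]‑2‑[(2R)‑1‑(TBS‑oxy)propan‑2‑yl]‑3‑[3‑(TBDPS‑oxy)propyl]‑4‑(1‑hydroxyprop‑2‑en‑1‑yl)‑5‑oxooxolane‑2‑carboxylic acid (carbinol epimers) | OC(=O)[C@]1([C@H](C)CO[Si](C)(C)C(C)(C)C)OC(=O)[C@@](CCOCc2ccccc2)(C(O)C=C)[C@@H]1CCCO[Si](c3ccccc3)(c3ccccc3)C(C)(C)C | intermediate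
24 | (2S,3S,4R)‑4‑[2‑(benzyloxy)ethyl]‑2‑[(2R)‑1‑(TBS‑oxy)propan‑2‑yl]‑3‑[3‑(TBDPS‑oxy)propyl]‑5‑oxo‑4‑(prop‑2‑enoyl)oxolane‑2‑carboxylic acid | OC(=O)[C@]1([C@H](C)CO[Si](C)(C)C(C)(C)C)OC(=O)[C@@](CCOCc2ccccc2)(C(=O)C=C)[C@@H]1CCCO[Si](c3ccccc3)(c3ccccc3)C(C)(C)C | intermediate
25 | (1R,5R,8S)‑1‑[2‑(benzyloxy)ethyl]‑5‑[(2R)‑1‑(TBS‑oxy)propan‑2‑yl]‑8‑[3‑(TBDPS‑oxy)propyl]‑6‑oxabicyclo[3.2.1]octane‑2,7‑dione | C(OCC[C@]12C(=O)O[C@]([C@H](C)CO[Si](C)(C)C(C)(C)C)(CCC1=O)[C@H]2CCCO[Si](c1ccccc1)(c1ccccc1)C(C)(C)C)c1ccccc1 | intermediate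
26 | (1R,2S,5R,8S)‑1‑[2‑(benzyloxy)ethyl]‑5‑[(2R)‑1‑(TBS‑oxy)propan‑2‑yl]‑8‑[3‑(TBDPS‑oxy)propyl]‑2‑hydroxy‑2‑methyl‑6‑oxabicyclo[3.2.1]octan‑7‑one | C(OCC[C@]12C(=O)O[C@]([C@H](C)CO[Si](C)(C)C(C)(C)C)(CC[C@]1(C)O)[C@H]2CCCO[Si](c1ccccc1)(c1ccccc1)C(C)(C)C)c1ccccc1 | intermediate
27 | (1R,2S,5R,8S)‑1‑[2‑(benzyloxy)ethyl]‑5‑[(2R)‑1‑(TBS‑oxy)propan‑2‑yl]‑8‑[3‑(TBDPS‑oxy)propyl]‑2‑methyl‑2‑(TES‑oxy)‑6‑oxabicyclo[3.2.1]octan‑7‑one | C(OCC[C@]12C(=O)O[C@]([C@H](C)CO[Si](C)(C)C(C)(C)C)(CC[C@]1(C)O[Si](CC)(CC)CC)[C@H]2CCCO[Si](c1ccccc1)(c1ccccc1)C(C)(C)C)c1ccccc1 | intermediate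
28 | (1R,2S,5R,8S)‑1‑[2‑(benzyloxy)ethyl]‑5‑[(2R)‑1‑(TBS‑oxy)propan‑2‑yl]‑8‑[3‑(TBDPS‑oxy)propyl]‑2‑methyl‑2‑(TES‑oxy)‑6‑oxabicyclo[3.2.1]octan‑7‑ol (anomers) | C(OCC[C@]12C(O)O[C@]([C@H](C)CO[Si](C)(C)C(C)(C)C)(CC[C@]1(C)O[Si](CC)(CC)CC)[C@H]2CCCO[Si](c1ccccc1)(c1ccccc1)C(C)(C)C)c1ccccc1 | intermediate
29 | (1S,2S,5R,8S)‑1‑[2‑(benzyloxy)ethyl]‑5‑[(2R)‑1‑(TBS‑oxy)propan‑2‑yl]‑8‑[3‑(TBDPS‑oxy)propyl]‑2‑methyl‑2‑(TES‑oxy)‑6‑oxabicyclo[3.2.1]octane | C(OCC[C@]12CO[C@]([C@H](C)CO[Si](C)(C)C(C)(C)C)(CC[C@]1(C)O[Si](CC)(CC)CC)[C@H]2CCCO[Si](c1ccccc1)(c1ccccc1)C(C)(C)C)c1ccccc1 | intermediate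
30 | 2‑[(1S,2S,5R,8S)‑5‑[(2R)‑1‑(TBS‑oxy)propan‑2‑yl]‑8‑[3‑(TBDPS‑oxy)propyl]‑2‑methyl‑2‑(TES‑oxy)‑6‑oxabicyclo[3.2.1]octan‑1‑yl]ethanol | OCC[C@]12CO[C@]([C@H](C)CO[Si](C)(C)C(C)(C)C)(CC[C@]1(C)O[Si](CC)(CC)CC)[C@H]2CCCO[Si](c1ccccc1)(c1ccccc1)C(C)(C)C | intermediate
31 | (1S,2S,5R,8S)‑1‑(2‑iodoethyl)‑5‑[(2R)‑1‑(TBS‑oxy)propan‑2‑yl]‑8‑[3‑(TBDPS‑oxy)propyl]‑2‑methyl‑2‑(TES‑oxy)‑6‑oxabicyclo[3.2.1]octane | ICC[C@]12CO[C@]([C@H](C)CO[Si](C)(C)C(C)(C)C)(CC[C@]1(C)O[Si](CC)(CC)CC)[C@H]2CCCO[Si](c1ccccc1)(c1ccccc1)C(C)(C)C | intermediate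
32 | α‑irone, commercial isomer mixture (racemic) | CC1=CCC(C)C(C)(C)C1/C=C/C(C)=O | starting material
33 | (3E)‑4‑[(1R,5S)‑2,5,6,6‑tetramethylcyclohex‑2‑en‑1‑yl]but‑3‑en‑2‑one | CC1=CC[C@H](C)C(C)(C)[C@@H]1/C=C/C(C)=O | intermediate
34 | diethyl (3E)‑4‑[(1R,5S)‑2,5,6,6‑tetramethylcyclohex‑2‑en‑1‑yl]buta‑1,3‑dien‑2‑yl phosphate (not isolated) | CC1=CC[C@H](C)C(C)(C)[C@@H]1/C=C/C(=C)OP(=O)(OCC)OCC | intermediate
35 | (3E)‑4‑[(1R,5S)‑2,5,6,6‑tetramethylcyclohex‑2‑en‑1‑yl]but‑3‑en‑1‑yne | CC1=CC[C@H](C)C(C)(C)[C@@H]1/C=C/C#C | intermediate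
36 | dimethyl[(1E,3E)‑2‑methyl‑4‑[(1R,5S)‑2,5,6,6‑tetramethylcyclohex‑2‑en‑1‑yl]buta‑1,3‑dien‑1‑yl]alane (not isolated) | CC1=CC[C@H](C)C(C)(C)[C@@H]1/C=C/C(C)=C/[Al](C)C | intermediate
37 | (1E,3E)‑1‑iodo‑2‑methyl‑4‑[(1R,5S)‑2,5,6,6‑tetramethylcyclohex‑2‑en‑1‑yl]buta‑1,3‑diene | CC1=CC[C@H](C)C(C)(C)[C@@H]1/C=C/C(C)=C/I | intermediate
38 | alkylzinc iodide from 31, zinc on the former CH2I carbon (not isolated) | I[Zn]CC[C@]12CO[C@]([C@H](C)CO[Si](C)(C)C(C)(C)C)(CC[C@]1(C)O[Si](CC)(CC)CC)[C@H]2CCCO[Si](c1ccccc1)(c1ccccc1)C(C)(C)C | intermediate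
39 | (1S,2S,5R,8S)‑5‑[(2R)‑1‑(TBS‑oxy)propan‑2‑yl]‑8‑[3‑(TBDPS‑oxy)propyl]‑2‑methyl‑1‑[(3E,5E)‑4‑methyl‑6‑[(1R,5S)‑2,5,6,6‑tetramethylcyclohex‑2‑en‑1‑yl]hexa‑3,5‑dien‑1‑yl]‑2‑(TES‑oxy)‑6‑oxabicyclo[3.2.1]octane | CC1=CC[C@H](C)C(C)(C)[C@@H]1/C=C/C(C)=C/CC[C@]12CO[C@]([C@H](C)CO[Si](C)(C)C(C)(C)C)(CC[C@]1(C)O[Si](CC)(CC)CC)[C@H]2CCCO[Si](c1ccccc1)(c1ccccc1)C(C)(C)C | intermediate
40 | (2R)‑2‑[(1S,2S,5R,8S)‑8‑[3‑(TBDPS‑oxy)propyl]‑2‑hydroxy‑2‑methyl‑1‑[(3E,5E)‑4‑methyl‑6‑[(1R,5S)‑2,5,6,6‑tetramethylcyclohex‑2‑en‑1‑yl]hexa‑3,5‑dien‑1‑yl]‑6‑oxabicyclo[3.2.1]octan‑5‑yl]propan‑1‑ol | CC1=CC[C@H](C)C(C)(C)[C@@H]1/C=C/C(C)=C/CC[C@]12CO[C@]([C@H](C)CO)(CC[C@]1(C)O)[C@H]2CCCO[Si](c1ccccc1)(c1ccccc1)C(C)(C)C | intermediate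
41 | (2S)‑2‑[(1S,2S,5R,8S)‑8‑[3‑(TBDPS‑oxy)propyl]‑2‑hydroxy‑2‑methyl‑1‑[(3E,5E)‑4‑methyl‑6‑[(1R,5S)‑2,5,6,6‑tetramethylcyclohex‑2‑en‑1‑yl]hexa‑3,5‑dien‑1‑yl]‑6‑oxabicyclo[3.2.1]octan‑5‑yl]propanal | CC1=CC[C@H](C)C(C)(C)[C@@H]1/C=C/C(C)=C/CC[C@]12CO[C@]([C@H](C)C=O)(CC[C@]1(C)O)[C@H]2CCCO[Si](c1ccccc1)(c1ccccc1)C(C)(C)C | intermediate
42 | (2S)‑2‑[(1S,2S,5R,8S)‑2‑hydroxy‑8‑(3‑hydroxypropyl)‑2‑methyl‑1‑[(3E,5E)‑4‑methyl‑6‑[(1R,5S)‑2,5,6,6‑tetramethylcyclohex‑2‑en‑1‑yl]hexa‑3,5‑dien‑1‑yl]‑6‑oxabicyclo[3.2.1]octan‑5‑yl]propanal | CC1=CC[C@H](C)C(C)(C)[C@@H]1/C=C/C(C)=C/CC[C@]12CO[C@]([C@H](C)C=O)(CC[C@]1(C)O)[C@H]2CCCO | target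

## Step count and least certain steps

Total: 28 steps (27 reactions and one separation). Longest linear sequence: 22 steps (1–4, 7–9, 11–21, 25–28).

**Step 15 (key step).**
- Risk: premature quenching of the tertiary radical before it reaches the enone terminus, by reduction to the C–H lactone, by intermolecular addition, or by polymerisation of the vinyl ketone. The bridging closure requires the acryloyl group to fold over the lactone, and the α‑acyloxy carboxylate is less easily oxidised than an α‑alkoxy one.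
- Fallback: set out from acid 24. Esterification with N‑hydroxyphthalimide (N,N′‑diisopropylcarbodiimide, CH2Cl2) should give the N‑acyloxyphthalimide F1. Under reductive photoredox conditions (Ru(bpy)3(PF6)2, Hantzsch ester, i‑Pr2NEt, CH2Cl2, blue LEDs) F1 accepts an electron and fragments to phthalimide, CO2 and the same Cb radical, now without base or carboxylate and with a hydrogen donor for the α‑keto radical. The closure comes back to the route at 25.

**Step 7.**
- Risk: incomplete control of the face of the allyl unit and erosion of the E geometry of 9. A ketone forces one carbonyl substituent into the axial site beside an isopinocampheyl group, the weak Felkin preference of the α‑centre of 5 points to the other face, and boratropic shift can leak Z isomer. Either process would give the Cd epimer.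
- Fallback: set out from alkyne 7 and keto ester 5 and move stereocontrol to an isolable boronic ester under chiral‑diol catalysis. Hydroboration of 7 with catecholborane gives the alkenyl catechol boronate F2. Exchange against propane‑1,3‑diol gives the (E)‑alkenyl dioxaborinane F3. Matteson homologation (BrCH2Cl, n‑BuLi, −78 °C) gives the geometrically fixed (E)‑allyl dioxaborinane F4. F4 adds to 5 in the presence of 3,3′‑Br2‑BINOL (the antipode that leads to 3S; both are available) and t‑BuOH in toluene, a catalysis developed for the crotylboration of ketones. It comes back at 10.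

**Step 13.**
- Risk: retro‑aldol of the lithium aldolate at the quaternary centre, incomplete deprotonation of the hindered C4–H beside the carboxylate, and loss of face selectivity, since the branched group on C2 stands on the face the aldehyde must use.
- Fallback: set out from 20 and switch to a Lewis‑acid aldol of a neutral nucleophile. The dianion 22 is silylated (Me3SiCl, −78 °C) to the trimethylsilyl ester O‑trimethylsilyl ketene acetal F5. F5 undergoes a Mukaiyama aldol addition with 21 (BF3·OEt2, CH2Cl2, −78 °C), which is irreversible under the conditions; the silyl ester is hydrolysed on work‑up. It comes back at 23.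

**Step 22.**
- Risk: insufficient separation or throughput of the enantiomers on the chiral phase.
- Fallback: set out from the racemic cis‑α‑irone cut of 32 (the achiral separation is kept). A haloform reaction (aq NaOCl, dioxane, 0 °C) gives the racemic cis acid F6. Crystallisation with 1‑phenylethylamine (the enantiomer with which the wanted salt is the less soluble one) gives the salt F7 of the (1R,5S) acid. Acidification frees the acid F8, and MeLi (2.2 equiv, Et2O, 0 °C) converts the carboxylate back into the methyl ketone. It comes back at 33.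

**Step 25.**
- Risk: slow zinc insertion into the hindered primary iodide, protonolysis of 38, β‑hydride elimination at palladium, and decomposition of the dienyl iodide during a slow coupling.
- Fallback: set out from 37 and 31 with the polarity reversed. Iodine–magnesium exchange of 37 (i‑PrMgCl·LiCl, THF, −20 °C) gives the dienylmagnesium chloride F9 with retention. F9 is coupled with alkyl iodide 31 under iron catalysis (Fe(acac)3, TMEDA, THF, 0 °C), a known coupling of alkenyl Grignard reagents with primary alkyl halides. It comes back at 39.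

## Further compounds

F1 | step 15 | 1,3‑dioxoisoindolin‑2‑yl ester (N‑acyloxyphthalimide) of acid 24 | O=C(ON1C(=O)c2ccccc2C1=O)[C@]3([C@H](C)CO[Si](C)(C)C(C)(C)C)OC(=O)[C@@](CCOCc4ccccc4)(C(=O)C=C)[C@@H]3CCCO[Si](c5ccccc5)(c5ccccc5)C(C)(C)C
F2 | step 7 | 2‑[(1E)‑5‑(TBDPS‑oxy)pent‑1‑en‑1‑yl]‑1,3,2‑benzodioxaborole | CC(C)(C)[Si](OCCC/C=C/B1Oc2ccccc2O1)(c1ccccc1)c1ccccc1
F3 | step 7 | 2‑[(1E)‑5‑(TBDPS‑oxy)pent‑1‑en‑1‑yl]‑1,3,2‑dioxaborinane | CC(C)(C)[Si](OCCC/C=C/B1OCCCO1)(c1ccccc1)c1ccccc1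
F4 | step 7 | 2‑[(2E)‑6‑(TBDPS‑oxy)hex‑2‑en‑1‑yl]‑1,3,2‑dioxaborinane | CC(C)(C)[Si](OCCC/C=C/CB1OCCCO1)(c1ccccc1)c1ccccc1
F5 | step 13 | trimethylsilyl ester O‑trimethylsilyl ketene acetal of 20 | C[Si](C)(C)OC(=O)[C@]1([C@H](C)CO[Si](C)(C)C(C)(C)C)OC(O[Si](C)(C)C)=C(CCOCc2ccccc2)[C@@H]1CCCO[Si](c3ccccc3)(c3ccccc3)C(C)(C)C
F6 | step 22 | racemic cis‑(2E)‑3‑(2,5,6,6‑tetramethylcyclohex‑2‑en‑1‑yl)prop‑2‑enoic acid (both enantiomers) | CC1=CC[C@H](C)C(C)(C)[C@@H]1/C=C/C(=O)O.CC1=CC[C@@H](C)C(C)(C)[C@H]1/C=C/C(=O)O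
F7 | step 22 | 1‑phenylethylammonium (2E)‑3‑[(1R,5S)‑2,5,6,6‑tetramethylcyclohex‑2‑en‑1‑yl]prop‑2‑enoate (the structure does not show the hand of the amine) | CC1=CC[C@H](C)C(C)(C)[C@@H]1/C=C/C(=O)[O-].CC([NH3+])c1ccccc1
F8 | step 22 | (2E)‑3‑[(1R,5S)‑2,5,6,6‑tetramethylcyclohex‑2‑en‑1‑yl]prop‑2‑enoic acid | CC1=CC[C@H](C)C(C)(C)[C@@H]1/C=C/C(=O)O
F9 | step 25 | [(1E,3E)‑2‑methyl‑4‑[(1R,5S)‑2,5,6,6‑tetramethylcyclohex‑2‑en‑1‑yl]buta‑1,3‑dien‑1‑yl]magnesium chloride | CC1=CC[C@H](C)C(C)(C)[C@@H]1/C=C/C(C)=C/[Mg]Cl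
A1 | alternative 1 | S‑methyl xanthate of the oxepane carbinol bearing the exocyclic alkoxyacrylate (either carbinol epimer) | C=CC[C@]1(C(OC(=S)SC)CCCO[Si](C)(C)C(C)(C)C)COC(=C(C)C(=O)OC)CC[C@]1(C)O[Si](CC)(CC)CC
A2 | alternative 1 | bridged ether ester | C=CC[C@]12CO[C@]([C@H](C)C(=O)OC)(CC[C@]1(C)O[Si](CC)(CC)CC)[C@H]2CCCO[Si](C)(C)C(C)(C)C
A3 | alternative 2 | cyclohexane tertiary alcohol with the angular methyl on Ca | COC(=O)C[C@]1(C)[C@@](C)(OC(C)=O)CC[C@](O)([C@H](C)CO[Si](C)(C)C(C)(C)C)[C@H]1CCCO[Si](c1ccccc1)(c1ccccc1)C(C)(C)C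
A4 | alternative 2 | bridged ether | COC(=O)C[C@]12CO[C@]([C@H](C)CO[Si](C)(C)C(C)(C)C)(CC[C@]1(C)OC(C)=O)[C@H]2CCCO[Si](c1ccccc1)(c1ccccc1)C(C)(C)C
A5 | alternative 3 | 1,4‑disubstituted cyclohexa‑1,3‑diene | CC(C)(C)C(=O)OCC[C@]1(CO)C(C)=CC=C([C@H](C)COCc2ccc(OC)cc2)[C@H]1CCCO[Si](C)(C)C(C)(C)C
A6 | alternative 3 | endoperoxide | CC(C)(C)C(=O)OCC[C@]1(CO)[C@@]2(C)OO[C@@](C=C2)([C@H](C)COCc3ccc(OC)cc3)[C@H]1CCCO[Si](C)(C)C(C)(C)C
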